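As the chemist at this bench, I count reagent before I reckon rates. Each substrate takes one reagent to reach first product, two for double and three for triple, so I carry one number, 2.50 for east and 2.00 for north: the reagent budget, charged [reagent] over charged [substrate].

| setting | cedar | larch | elm | north | east |
|---|---|---|---|---|---|
| substrate | 0.80 M | 0.80 M | 0.80 M | 0.80 M | 0.80 M |
| reagent | 1.5 M | 1.9 M | 2.3 M | 1.60 M | 2.00 M |
| remark | run made earlier | run made earlier | run made earlier |  |  |
| time |  |  |  | 5.0 d | 5.0 d |

| run | time / d | double product / % | triple product / % |
|---|---|---|---|
| cedar | 0.208 | 12 | 2 |
| cedar | 0.417 | 22 | 4 |
| cedar | 0.625 | 29 | 7 |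
| cedar | 1.25 | 39 | 12 |
| cedar | 2.50 | 45 | 22 |
| larch | 0.500 | 33 | 7 |
| larch | 1.04 | 45 | 19 |
| larch | 1.67 | 48 | 31 |
| larch | 2.08 | 46 | 34 |
| larch | 2.50 | 44 | 35 |
| elm | 0.208 | 25 | 4 |
| elm | 0.625 | 46 | 16 |
| elm | 1.25 | 46 | 34 |
| elm | 1.67 | 39 | 47 |
| elm | 2.50 | 34 | 53 |

(readings scatter by 2 percentage points)

1. which of these holds the largest part of the substrate at the end of north (triple product / substrate / first product / double product)
2. which of these holds the largest part of the substrate at the end of east (triple product / substrate / first product / double product)
3. how much double product is there at the end of east, in percent of the substrate charged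

Who leads north? In larch at 2.50 d, double and triple together have taken 1.93 equivalents, close to north's budget, yet double stands above triple, 44% to 35%. So I expect double ahead in north.

Who leads east? Reading a quarter of the way from larch to elm at that time gives double 41.5% and triple 39.5%, about level, with 2.02 equivalents taken. East's budget of 2.50 stands above those 2.02 equivalents, and elm at that time has triple ahead, 53% to 34%, so I expect triple ahead in east.

How much double? Suppose the budget is spent and 87.0% of the substrate stands as double or triple, as in elm's last reading, the rest as first product. Then east holds 63.0% triple product and 24.0% double product. Elm's double is still falling, so I take the midpoint between 41.5% and that spent-budget figure: 32.8%.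

The forecast says double product for north, triple product for east and 35% double (range 31% to 40%), 2.2 percentage points above mine, holding that “Product distribution therefore depends mainly on reagent per substrate and the integral of reagent over time”.

The flasks give double product for north, triple product for east, and 36.6% double in east.

    reagent + double product → triple product (k = 5.68 × 10⁻⁴ /M/min)
    reagent → decomposition product (k = 8.14 × 10⁻⁶ /min)
    substrate + reagent → first product (k = 0.00172 /M/min)
    2 substrate → self-condensation product (k = 1.89 × 10⁻⁴ /M/min)
    reagent + first product → double product (k = 0.00166 /M/min)

East's products have taken 2.37 of its budget of 2.50 equivalents, and 4.13% of its reagent remains. A neighbour like east but charged with 0.50 M of reagent has a budget of 0.625. Its products at 5.00 d have taken 0.619, and reagent, the limiting reagent here, is down to 0.125% of its charge. That neighbour holds 30.3% first product, 13.8% double product, 1.34% triple product and 22% unbound substrate.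

The readings stem from a simulated flask on assumed constants; scatter was added.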